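(The data were generated by integration for substances that don't exist; the scatter is artificial.)

A leftover opens this: after 10.0 d, 32.7% of the starting material remains in Friday's run and 32.1% in Thursday's, from charges of 1.1 M and 1.8 M, so I count in fractions of the charge and follow one molecule.

| flask | starting material | remark | time |
|---|---|---|---|
| Friday's | 1.1 M | run made earlier |  |
| Thursday's | 1.8 M | run made earlier |  |
| flask | 0.80 M |  | 15 d |

| run | time / d | isomer of the product A / % | target / % | starting material / % |
|---|---|---|---|---|
| Friday's | 0.500 | 0.9 | 27.5 | 66.0 |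
| Friday's | 1.25 | 2.1 | 37.1 | 49.2 |
| Friday's | 2.50 | 2.8 | 40.4 | 42.5 |
| Friday's | 4.00 | 4.0 | 38.5 | 39.3 |
| Friday's | 5.00 | 4.9 | 37.5 | 39.0 |
| Friday's | 8.00 | 5.9 | 33.9 | 35.1 |
| Friday's | 10.0 | 7.6 | 31.4 | 32.7 |
| Thursday's | 0.500 | 1.1 | 27.3 | 65.5 |
| Thursday's | 1.25 | 1.6 | 37.6 | 49.4 |
| Thursday's | 2.50 | 2.2 | 39.3 | 42.2 |
| Thursday's | 4.00 | 3.4 | 38.8 | 39.5 |
| Thursday's | 5.00 | 4.8 | 37.3 | 38.7 |
| Thursday's | 8.00 | 6.1 | 33.6 | 35.3 |
| Thursday's | 10.0 | 7.8 | 31.8 | 32.1 |

(standard deviation of a reading: 0.5 percentage points)

- the numbers in the tables scatter by 0.5 percentage points (one standard deviation)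
- steps thought possible: starting material <-> target; starting material <-> isomer of the product A; starting material <-> third isomer; target <-> isomer of the product B

- ratio of isomer of the product A to target at 50 min
- ratio of isomer of the product A to target at 15 d

I draw target first. Averaged over both runs, it reads 27.4% at 0.500 d and stands near 39.8% at 2.50 d. If I take that as the level of one exponential, the knee rate is 2.33 /d, so the slope at the start is 0.927 /d.

Between 4.00 d and 10.0 d, the gain of isomer of the product A, set against the starting material present, gives the leak, 0.0186 /d: as read from the two runs, the net chance per day that a molecule sitting as starting material leaves for isomer of the product A.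

At 50 min, earlier than the knee time of 0.429 d, I expect the ratio to be near leak over slope, a selectivity factor of 0.0200. Later, the two runs read target falling by 0.0336 /d. Carrying that on, and letting starting material fall at the same pace, I expect target in the 0.80 M flask to reach 26.7% at 15 d and the leak to lift isomer of the product A to 10.5%, a ratio of 0.392.

The forecast gives 0.022 (0.017 to 0.029) and 0.385 (0.35 to 0.42), holding that “the steps behave as first order”. My early figure is lower than its own.

The flask gives 0.0206 and 0.392.

    starting material ⇌ target (K = 0.920, k = 0.0413 /h)
    starting material ⇌ isomer of the product A (K = 2.51, k = 8.24 × 10⁻⁴ /h)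
    starting material ⇌ third isomer (K = 91.2, k = 0.00209 /h)
    target ⇌ isomer of the product B (K = 0.211, k = 0.0370 /h)

In the flask, from 7.50 d to 15.0 d, starting material goes from 35.7% to 28.3%. The leak on their mean gives 4.46%, and isomer of the product A gains 4.2 percentage points. With the leak counted per molecule, I reckon 0.0200 and 0.392 again for the neighbour flask at 1.4 M. That flask gives 0.0206 and, from isomer of the product A at 10.6% and target at 26.9%, 0.392.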